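**Retrosynthetic overview**
- The target comes from its tetrakis(methoxymethyl) ether; the C2–aryl bond is cut to a 2-bromobenzofuran (ring A part) and a ring B arylzinc.
- The furan ring is the only ring that is built, and it is formed last: an intramolecular copper-catalysed C–O coupling of a 2-(2,2-dibromovinyl)phenol closes it.
- That phenol and the (R) centre come from an enantioselective aromatic Claisen rearrangement of the (E)-2-methylbut-2-enyl ether of protected 2,4,6-trihydroxybenzaldehyde. The ether oxygen becomes O1 and the allyl group lands on the future C7, so the regiochemistry is fixed.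
- Ring B comes from 5-bromoresorcinol; both prenyl groups are first attached through oxygen as 1,1-dimethylallyl ethers and moved to carbon by a double Claisen rearrangement.
- Both benzene rings are bought.

Assumption: the facial sense of the proposed copper–bis(oxazoline) Claisen catalyst cannot be known in advance; both mirror images of the ligand are commercial, and the one giving (R)-6 is used.

**Step 1**
Reactants: 1 2,4,6-trihydroxybenzaldehyde; 2 chloromethyl methyl ether (MOMCl)
Product: 3 2-hydroxy-4,6-bis(methoxymethoxy)benzaldehyde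
Conditions: MOMCl (2.1 equiv), i-Pr2NEt (2.5 equiv), CH2Cl2, 0 °C → rt
Reagents that add atoms: chloromethyl methyl ether (2), COCCl
Why: Chemoselective O-alkylation (acetal protection) with 2.1 equiv of MOMCl caps the 4-OH and one ortho-OH, while the last ortho-OH stays locked in its hydrogen bond to the formyl group and is kept as the handle for step 2.

**Step 2**
Reactants: 3 2-hydroxy-4,6-bis(methoxymethoxy)benzaldehyde; 4 (E)-1-bromo-2-methylbut-2-ene (tiglyl bromide)
Product: 5 2,4-bis(methoxymethoxy)-6-{[(2E)-2-methylbut-2-en-1-yl]oxy}benzaldehyde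
Conditions: K2CO3 (2 equiv), DMF, 40 °C
Reagents that add atoms: (E)-1-bromo-2-methylbut-2-ene (4), C/C=C(\C)CBr
Why: Williamson ether synthesis in which the phenoxide displaces the primary allylic bromide by SN2 at CH2, so the E-trisubstituted alkene is kept and all three oxygens of ring A are now differentiated.

**Step 3**
Reactants: 5 2,4-bis(methoxymethoxy)-6-{[(2E)-2-methylbut-2-en-1-yl]oxy}benzaldehyde
Product: 6 2-hydroxy-4,6-bis(methoxymethoxy)-3-[(2R)-3-methylbut-3-en-2-yl]benzaldehyde
Conditions: Cu(OTf)2 (10 mol%), t-Bu-box [2,2'-(propane-2,2-diyl)bis(4-tert-butyl-4,5-dihydrooxazole), 12 mol%, whichever enantiomer leads to (R)-6], 2,6-di-tert-butylpyridine (20 mol%), 4 Å MS, CH2Cl2, 25–40 °C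
Reagents that add atoms: none
Why: Proposed new method: a divalent copper bis(oxazoline) Lewis acid should chelate the formyl oxygen and the allyl ether oxygen of 5 in a six-membered ring, which polarises the O–CH2 bond (charge-accelerated aromatic Claisen rearrangement, helped by the alkoxy groups ortho and para to the migration terminus) and holds the arene in the ligand plane, so that the E-configured 2-methylbut-2-enyl chain reaches C3 through a chair transition state only from the face not blocked by a tert-butyl group, setting the (R) benzylic centre before tautomerisation to the phenol; the closest known reactions are the copper bis(oxazoline)-catalysed enantioselective Claisen rearrangements of 2-alkoxycarbonyl allyl vinyl ethers and of ester-bearing allyl 2-naphthyl ethers, whereas a monocyclic 2-(allyloxy)benzaldehyde with a trisubstituted allyl group has not been shown.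

**Step 4**
Reactants: 6 2-hydroxy-4,6-bis(methoxymethoxy)-3-[(2R)-3-methylbut-3-en-2-yl]benzaldehyde; 7 carbon tetrabromide
Product: 8 2-(2,2-dibromoethenyl)-3,5-bis(methoxymethoxy)-6-[(2R)-3-methylbut-3-en-2-yl]phenol
Conditions: CBr4 (2 equiv), PPh3 (4 equiv), Et3N (2 equiv), CH2Cl2, 0 °C
Reagents that add atoms: carbon tetrabromide (7), BrC(Br)(Br)Br
Why: Ramirez gem-dibromoolefination (first stage of the Corey–Fuchs sequence), a Wittig reaction of Ph3P=CBr2 with the formyl group that tolerates the free phenol, with Et3N shielding the acetals from HBr.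

**Step 5**
Reactants: 9 5-bromobenzene-1,3-diol (5-bromoresorcinol); 10 3-chloro-3-methylbut-1-yne
Product: 11 1-bromo-3,5-bis[(2-methylbut-3-yn-2-yl)oxy]benzene
Conditions: 3-chloro-3-methylbut-1-yne (3 equiv), DBU (3.2 equiv), CuCl2·2H2O (1 mol%), MeCN, 0 °C → rt
Reagents that add atoms: 3-chloro-3-methylbut-1-yne (10), C#CC(C)(C)Cl
Why: Copper-catalysed propargylic etherification in which the tertiary propargylic chloride is activated as a copper acetylide and both phenoxides add at the tertiary carbon, the aryl bromide being inert.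

**Step 6**
Reactants: 11 1-bromo-3,5-bis[(2-methylbut-3-yn-2-yl)oxy]benzene
Product: 12 1-bromo-3,5-bis[(2-methylbut-3-en-2-yl)oxy]benzene
Conditions: H2 (1 atm), Pd/CaCO3 poisoned with Pb(OAc)2, quinoline, EtOAc, rt, stopped after 2 equiv H2
Reagents that add atoms: none
Why: Lindlar semihydrogenation on lead-poisoned palladium reduces the two terminal alkynes to vinyl groups and stops there, leaving the C–Br bond intact.

**Step 7**
Reactants: 12 1-bromo-3,5-bis[(2-methylbut-3-en-2-yl)oxy]benzene; 2 chloromethyl methyl ether (MOMCl)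
Product: 14 3-bromo-1,5-bis(methoxymethoxy)-2,4-bis(3-methylbut-2-en-1-yl)benzene, via free diprenylbromoresorcinol 13 (not isolated)
Conditions: i-Pr2NEt (3 equiv), xylene, 140 °C (sealed); then 0 °C → rt, MOMCl (2.4 equiv)
Reagents that add atoms: chloromethyl methyl ether (2), COCCl
Why: Two thermal aromatic Claisen rearrangements ([3,3]) of the tertiary allyl ethers deliver linear prenyl groups to the ortho carbons next to bromine, the site favoured both by the electron-withdrawing meta-bromine and by being para to the other oxygen, and the two freed phenols are capped in the same pot by MOM protection.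

**Step 8**
Reactants: 8 2-(2,2-dibromoethenyl)-3,5-bis(methoxymethoxy)-6-[(2R)-3-methylbut-3-en-2-yl]phenol; 14 3-bromo-1,5-bis(methoxymethoxy)-2,4-bis(3-methylbut-2-en-1-yl)benzene
Product: 18 2-[3,5-bis(methoxymethoxy)-2,6-bis(3-methylbut-2-en-1-yl)phenyl]-4,6-bis(methoxymethoxy)-7-[(2R)-3-methylbut-3-en-2-yl]-1-benzofuran, via 2-bromobenzofuran 15 (not isolated), via aryllithium 16 (not isolated), via arylzinc chloride 17 (not isolated)
Conditions: flask A: 8, CuI (5 mol%), K3PO4 (2 equiv), THF, 80 °C; flask B: 14, n-BuLi (1.0 equiv), THF, −78 °C, 30 min, then ZnCl2 (1.1 equiv), → rt; B added to A, Pd(OAc)2 (3 mol%), SPhos (6 mol%), 60 °C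
Reagents that add atoms: none
Why: Monovalent copper activates the vinylic C–Br bond cis to the arene and the neighbouring phenoxide closes the furan ring by an intramolecular Ullmann-type C–O coupling (the ring-forming key bond), after which the remaining 2-bromide undergoes a Negishi coupling with the hindered arylzinc on zerovalent palladium/SPhos, the weak base and the non-basic organozinc leaving the benzylic stereocentre untouched.

**Step 9**
Reactants: 18 2-[3,5-bis(methoxymethoxy)-2,6-bis(3-methylbut-2-en-1-yl)phenyl]-4,6-bis(methoxymethoxy)-7-[(2R)-3-methylbut-3-en-2-yl]-1-benzofuran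
Product: 20 2-[3,5-dihydroxy-2,6-bis(3-methylbut-2-en-1-yl)phenyl]-7-[(2R)-3-methylbut-3-en-2-yl]-1-benzofuran-4,6-diol (CNP0208883.1), via tetrakis(trimethylsilyl) ether 19 (not isolated)
Conditions: TMSOTf (8 equiv), 2,2'-bipyridyl (12 equiv), MeCN, 0 °C → rt; then H2O, rt
Reagents that add atoms: none
Why: MOM deprotection by acetal-to-silyl ether exchange with the TMSOTf/2,2'-bipyridyl complex and mild hydrolysis removes all four acetals without protic acid, so the three ortho-allyl phenol pairs cannot cyclise to chromans or dihydrobenzofurans and the stereocentre is not touched.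

**Compound list**
1 | 2,4,6-trihydroxybenzaldehyde | O=Cc1c(O)cc(O)cc1O | starting material
2 | chloromethyl methyl ether | COCCl | starting material
3 | 2-hydroxy-4,6-bis(methoxymethoxy)benzaldehyde | O=Cc1c(O)cc(OCOC)cc1OCOC | intermediate
4 | (E)-1-bromo-2-methylbut-2-ene | C/C=C(\C)CBr | starting material
5 | 2,4-bis(methoxymethoxy)-6-{[(2E)-2-methylbut-2-en-1-yl]oxy}benzaldehyde | C/C=C(\C)COc1cc(OCOC)cc(OCOC)c1C=O | intermediate
6 | 2-hydroxy-4,6-bis(methoxymethoxy)-3-[(2R)-3-methylbut-3-en-2-yl]benzaldehyde | C=C(C)[C@@H](C)c1c(O)c(C=O)c(OCOC)cc1OCOC | intermediate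
7 | carbon tetrabromide | BrC(Br)(Br)Br | starting material
8 | 2-(2,2-dibromoethenyl)-3,5-bis(methoxymethoxy)-6-[(2R)-3-methylbut-3-en-2-yl]phenol | C=C(C)[C@@H](C)c1c(O)c(C=C(Br)Br)c(OCOC)cc1OCOC | intermediate
9 | 5-bromobenzene-1,3-diol | Oc1cc(O)cc(Br)c1 | starting material
10 | 3-chloro-3-methylbut-1-yne | C#CC(C)(C)Cl | starting material
11 | 1-bromo-3,5-bis[(2-methylbut-3-yn-2-yl)oxy]benzene | C#CC(C)(C)Oc1cc(Br)cc(OC(C)(C)C#C)c1 | intermediate
12 | 1-bromo-3,5-bis[(2-methylbut-3-en-2-yl)oxy]benzene | C=CC(C)(C)Oc1cc(Br)cc(OC(C)(C)C=C)c1 | intermediate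
13 | 5-bromo-4,6-bis(3-methylbut-2-en-1-yl)benzene-1,3-diol | CC(C)=CCc1c(O)cc(O)c(CC=C(C)C)c1Br | intermediate
14 | 3-bromo-1,5-bis(methoxymethoxy)-2,4-bis(3-methylbut-2-en-1-yl)benzene | COCOc1cc(OCOC)c(CC=C(C)C)c(Br)c1CC=C(C)C | intermediate
15 | 2-bromo-4,6-bis(methoxymethoxy)-7-[(2R)-3-methylbut-3-en-2-yl]-1-benzofuran | C=C(C)[C@@H](C)c1c(OCOC)cc(OCOC)c2cc(Br)oc12 | intermediate
16 | [3,5-bis(methoxymethoxy)-2,6-bis(3-methylbut-2-en-1-yl)phenyl]lithium | [Li]c1c(CC=C(C)C)c(OCOC)cc(OCOC)c1CC=C(C)C | intermediate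
17 | chloro[3,5-bis(methoxymethoxy)-2,6-bis(3-methylbut-2-en-1-yl)phenyl]zinc | Cl[Zn]c1c(CC=C(C)C)c(OCOC)cc(OCOC)c1CC=C(C)C | intermediate
18 | 2-[3,5-bis(methoxymethoxy)-2,6-bis(3-methylbut-2-en-1-yl)phenyl]-4,6-bis(methoxymethoxy)-7-[(2R)-3-methylbut-3-en-2-yl]-1-benzofuran | C=C(C)[C@@H](C)c1c(OCOC)cc(OCOC)c2cc(-c3c(CC=C(C)C)c(OCOC)cc(OCOC)c3CC=C(C)C)oc12 | intermediate
19 | tetrakis(trimethylsilyl) ether of the target | C=C(C)[C@@H](C)c1c(O[Si](C)(C)C)cc(O[Si](C)(C)C)c2cc(-c3c(CC=C(C)C)c(O[Si](C)(C)C)cc(O[Si](C)(C)C)c3CC=C(C)C)oc12 | intermediate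
20 | 2-[3,5-dihydroxy-2,6-bis(3-methylbut-2-en-1-yl)phenyl]-7-[(2R)-3-methylbut-3-en-2-yl]-1-benzofuran-4,6-diol | C=C(C)[C@@H](C)c1c(O)cc(O)c2cc(-c3c(CC=C(C)C)c(O)cc(O)c3CC=C(C)C)oc12 | target

**Step count and risks**
Total steps: 9. Longest linear sequence: 6 (steps 1, 2, 3, 4, 8, 9).

Step 3 (the proposed new reaction) is the most likely to fail. It may give low enantioselectivity, a competing [1,3] shift through an ion pair, or loss of an acetal on the Lewis acid. The fallback uses known chemistry and sets out from 5. Heating 5 in N,N-diethylaniline at 180 °C (thermal aromatic Claisen rearrangement) gives racemic 2-hydroxy-4,6-bis(methoxymethoxy)-3-(3-methylbut-3-en-2-yl)benzaldehyde F1. Its phenol is acylated with (1S)-camphanic chloride (Et3N, DMAP, CH2Cl2), and the (R)-configured camphanate F2 is separated from the (S)-configured camphanate F3 by chromatography or crystallisation. Methanolysis of F2 (K2CO3, MeOH, 0 °C) brings the route back at 6.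

Step 7 may give the 2,4-diprenyl isomer (migration to the carbon between the two oxygens) or lose isoprene from the tertiary ethers. The fallback sets out from 9 and places the prenyl groups by halogenation and cross-coupling instead of rearrangement. Protection with MOMCl/i-Pr2NEt gives 1-bromo-3,5-bis(methoxymethoxy)benzene F4. Twofold iodination with NIS in MeCN, para to each acetal oxygen, gives 3-bromo-2,4-diiodo-1,5-bis(methoxymethoxy)benzene F5. A twofold Suzuki–Miyaura coupling of the two C–I bonds with 3-methylbut-2-enylboronic acid pinacol ester (Pd(OAc)2, a bulky biarylphosphine chosen for attack at the CH2 end, K3PO4, THF/H2O, 40 °C) leaves the C–Br bond and comes back at 14.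

Step 8 may fail in the one-pot copper/palladium sequence or in forming the hindered arylzinc next to two allylic CH2 groups. The fallback sets out from 6 (and uses 14 as the aryl bromide) and closes the furan by alkyne cycloisomerisation instead. Silylation of 6 (TBSOTf, 2,6-lutidine) gives the tert-butyldimethylsilyl ether F6. Colvin homologation (TMSCHN2, LDA, THF, −78 °C → rt) gives the arylacetylene F7. Copper-free Sonogashira coupling with 14 (PdCl2(MeCN)2, XPhos, Cs2CO3, MeCN, 80 °C) gives the diarylacetylene F8. TBAF in THF at 60 °C removes the silyl group and the phenoxide closes the furan by 5-endo-dig C–O addition, coming back at 18.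

**Further compounds**
F1 | step 3 | racemic 2-hydroxy-4,6-bis(methoxymethoxy)-3-(3-methylbut-3-en-2-yl)benzaldehyde | C=C(C)C(C)c1c(O)c(C=O)c(OCOC)cc1OCOC
F2 | step 3 | 2-formyl-3,5-bis(methoxymethoxy)-6-[(2R)-3-methylbut-3-en-2-yl]phenyl (1S,4R)-camphanate | C=C(C)[C@@H](C)c1c(OC(=O)[C@@]23CC[C@@](C)(C(=O)O2)C3(C)C)c(C=O)c(OCOC)cc1OCOC
F3 | step 3 | 2-formyl-3,5-bis(methoxymethoxy)-6-[(2S)-3-methylbut-3-en-2-yl]phenyl (1S,4R)-camphanate | C=C(C)[C@H](C)c1c(OC(=O)[C@@]23CC[C@@](C)(C(=O)O2)C3(C)C)c(C=O)c(OCOC)cc1OCOC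
F4 | step 7 | 1-bromo-3,5-bis(methoxymethoxy)benzene | COCOc1cc(Br)cc(OCOC)c1
F5 | step 7 | 3-bromo-2,4-diiodo-1,5-bis(methoxymethoxy)benzene | COCOc1cc(OCOC)c(I)c(Br)c1I
F6 | step 8 | 2-[(tert-butyldimethylsilyl)oxy]-4,6-bis(methoxymethoxy)-3-[(2R)-3-methylbut-3-en-2-yl]benzaldehyde | C=C(C)[C@@H](C)c1c(O[Si](C)(C)C(C)(C)C)c(C=O)c(OCOC)cc1OCOC
F7 | step 8 | tert-butyl{2-ethynyl-3,5-bis(methoxymethoxy)-6-[(2R)-3-methylbut-3-en-2-yl]phenoxy}dimethylsilane | C=C(C)[C@@H](C)c1c(O[Si](C)(C)C(C)(C)C)c(C#C)c(OCOC)cc1OCOC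
F8 | step 8 | tert-butyl{2-{[3,5-bis(methoxymethoxy)-2,6-bis(3-methylbut-2-en-1-yl)phenyl]ethynyl}-3,5-bis(methoxymethoxy)-6-[(2R)-3-methylbut-3-en-2-yl]phenoxy}dimethylsilane | C=C(C)[C@@H](C)c1c(O[Si](C)(C)C(C)(C)C)c(C#Cc2c(CC=C(C)C)c(OCOC)cc(OCOC)c2CC=C(C)C)c(OCOC)cc1OCOC
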